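**Assumption:** the target has no stereocentres, so it is achiral and "single enantiomer" does not constrain the route. The only stereocentres in the route are transient and racemic, and they are erased in step 3. I also assume 5-bromo-2-methylpent-1-ene is commercially available.

## Retrosynthetic overview
- Target ← O-acetylation of the 2-hydroxy-3-isopropyl-naphthoquinone.
- That hydroxyquinone ← nucleophilic epoxidation and base-mediated isomerisation of the 3-isopropyl-naphthoquinone. The oxygen goes to C2 because it is the only remaining quinone C–H.
- The 3-isopropyl-naphthoquinone ← key step: Ag/persulfate radical decarboxylative isopropylation (from isobutyric acid) of 7-methyl-8-(4-methylpent-4-enyl)-1,4-naphthoquinone.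
- That naphthoquinone ← Diels–Alder of 1,4-benzoquinone with a 1-alkyl-2-methylbutadiene generated in situ from an alkylated 3-methylsulfolene, then DDQ aromatisation.
- Ring order: the quinone ring is already present in benzoquinone, the benzo ring is built by the Diels–Alder, and the side chain and methyl are carried in by the diene.

## Route

**Step 1**
Reactants: 1 (3-methyl-2,5-dihydrothiophene 1,1-dioxide), 2 (5-bromo-2-methylpent-1-ene)
Product: 3 (3-methyl-2-(4-methylpent-4-en-1-yl)-2,5-dihydrothiophene 1,1-dioxide, racemic)
Conditions: LiHMDS (1.05 equiv), THF/HMPA 4:1, –100 → –78 °C; add 2, warm to –40 °C.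
Reagents that add atoms: none (LiHMDS is only a base).
Why: Deprotonation of 1 at C2 gives an allylic α-sulfonyl anion, and alkylation there is SN2 alkylation of a sulfolene anion. Putting the chain at C2, next to the methyl-bearing carbon, sets the 1-alkyl-2-methyl diene pattern that becomes C8-chain/C7-methyl. The C2 stereocentre is racemic and is destroyed in step 2.

**Step 2**
Reactants: 3, 4 (1,4-benzoquinone)
Product: 5 (cis-7-methyl-8-(4-methylpent-4-en-1-yl)-4a,5,8,8a-tetrahydronaphthalene-1,4-dione, racemic)
Conditions: 4 (2 equiv), BHT, xylene, sealed tube, 125 °C, 12 h.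
Reagents that add atoms: none (SO2 is lost).
Why: Retro-cheletropic SO2 loss gives the (E)-diene CH2=CH–C(Me)=CH–R in situ, and it is trapped by benzoquinone in a Diels–Alder reaction. Benzoquinone is symmetric, so there is no regiochemistry problem. The cis ring fusion is set by the endo transition state, and the three sp3 stereocentres are erased in step 3.

**Step 3**
Reactants: 5
Product: 6 (7-methyl-8-(4-methylpent-4-en-1-yl)naphthalene-1,4-dione)
Conditions: DDQ (2.3 equiv), 1,4-dioxane, 90 °C, 3 h.
Reagents that add atoms: none.
Why: Enolisation of the adduct to the dihydro-hydroquinone is followed by two DDQ dehydrogenations (dehydrogenative aromatisation). This removes all stereocentres, and the unactivated 1,1-disubstituted side-chain alkene is not a hydride donor.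

**Step 4**
Reactants: 6, 7 (isobutyric acid)
Product: 8 (3-isopropyl-7-methyl-8-(4-methylpent-4-en-1-yl)naphthalene-1,4-dione)
Conditions: 7 (3 equiv), AgNO3 (0.3 equiv), (NH4)2S2O8 (1.5 equiv), MeCN/H2O 1:1, 75 °C, 1–2 h; stop at partial conversion and chromatograph off any C2 isomer.
Reagents that add atoms: none (the isopropyl group comes from reactant 7).
Why: Proposed new method: Ag(II)-mediated oxidative decarboxylation gives the isopropyl radical, which adds to the quinone C=C and is re-oxidised to the quinone (Kochi–Anderson/Minisci-type decarboxylative alkylation, extended here to an unsymmetrical peri-substituted substrate carrying a free alkene). The nucleophilic radical should prefer C3 for two reasons. C3 is β to C1=O, which is twisted by the peri 8-alkyl group and is therefore the better acceptor. C4=O is deactivated by the para 7-methyl group. The 1,1-disubstituted alkene is a far poorer acceptor than the quinone for a nucleophilic radical.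

**Step 5**
Reactants: 8
Product: 10 (2-hydroxy-3-isopropyl-7-methyl-8-(4-methylpent-4-en-1-yl)naphthalene-1,4-dione), via transient epoxide 9
Conditions: 30% aq. H2O2 (5 equiv), Na2CO3 (2 equiv), THF/MeOH/H2O, 0 °C, 30 min; then 1 M NaOH (3 equiv), 0 °C → rt, 1 h; acidify with 1 M HCl.
Reagents that add atoms: hydrogen peroxide, OO.
Why: Weitz–Scheffer nucleophilic epoxidation of the quinone C2=C3 leaves the isolated alkene untouched. Base then removes the only epoxide α-H (C2–H), and E1cB opening of the C3–O bond gives the 2-hydroxy-3-isopropylquinone (the known menadione-epoxide to 2-hydroxy-3-alkylquinone isomerisation). Regiochemistry is fixed by the isopropyl group, and no stereocentre is formed.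

**Step 6**
Reactants: 10
Product: 11 (acetylsalvipisone)
Conditions: Ac2O (3 equiv), pyridine (5 equiv), DMAP (0.1 equiv), CH2Cl2, 0 °C → rt, 2 h.
Reagents that add atoms: acetic anhydride, CC(=O)OC(C)=O.
Why: O-Acylation of the vinylogous-acid enol (simple esterification) gives the 2-acetoxy-1,4-quinone. The alkene is untouched and there are no stereocentres.

## Compound list
1 | 3-methyl-2,5-dihydrothiophene 1,1-dioxide | CC1=CCS(=O)(=O)C1 | starting material
2 | 5-bromo-2-methylpent-1-ene | C=C(C)CCCBr | starting material
3 | 3-methyl-2-(4-methylpent-4-en-1-yl)-2,5-dihydrothiophene 1,1-dioxide (racemic) | C=C(C)CCCC1C(C)=CCS1(=O)=O | intermediate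
4 | 1,4-benzoquinone | O=C1C=CC(=O)C=C1 | starting material
5 | cis-7-methyl-8-(4-methylpent-4-en-1-yl)-4a,5,8,8a-tetrahydronaphthalene-1,4-dione (racemic) | O=C1C=CC(=O)C2CC=C(C)C(CCCC(C)=C)C12 | intermediate
6 | 7-methyl-8-(4-methylpent-4-en-1-yl)naphthalene-1,4-dione | Cc1ccc2C(=O)C=CC(=O)c2c1CCCC(C)=C | intermediate
7 | isobutyric acid | CC(C)C(=O)O | starting material
8 | 3-isopropyl-7-methyl-8-(4-methylpent-4-en-1-yl)naphthalene-1,4-dione | Cc1ccc2C(=O)C(C(C)C)=CC(=O)c2c1CCCC(C)=C | intermediate
9 | 2,3-epoxy-3-isopropyl-2,3-dihydro analogue of 8 (transient, racemic) | Cc1ccc2C(=O)C3(C(C)C)OC3C(=O)c2c1CCCC(C)=C | intermediate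
10 | 2-hydroxy-3-isopropyl-7-methyl-8-(4-methylpent-4-en-1-yl)naphthalene-1,4-dione | Cc1ccc2C(=O)C(C(C)C)=C(O)C(=O)c2c1CCCC(C)=C | intermediate
11 | acetylsalvipisone | C=C(C)CCCc1c(C)ccc2c1C(=O)C(OC(C)=O)=C(C(C)C)C2=O | target

## Totals
Total steps: 6. Longest linear sequence: 6 (1 → 3 → 5 → 6 → 8 → 10 → 11).

## Three steps most likely to fail
1. **Step 4 (regioselectivity of isopropylation, and persulfate tolerance of the alkene).** The C3:C2 ratio may be poor, or SO4•– may attack the side-chain alkene.
   Fallback (different approach): alkylate benzoquinone itself with the same radical chemistry (symmetric substrate, no regiochemistry problem). Then run the Diels–Alder of 2-isopropylbenzoquinone with the diene from 3 under BF3 control, separate the regioisomers, and continue with steps 3, 5 and 6.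
2. **Step 5 (peroxide over-oxidation, or slow E1cB because of peri strain in the C1 enolate).**
   Fallback (different approach): bypass it with an oxygen-directed cycloaddition. React the diene from 3 with 2-acetoxy- or 2-methoxybenzoquinone, where the oxygen polarises the dienophile. Isopropylate the sole remaining C3–H with the step 4 radical conditions, then re-acetylate (or demethylate and acetylate).
3. **Step 1 (C2 versus C5 alkylation of the 3-methylsulfolene anion, and anion ring-opening).**
   Fallback (different approach): make the (E)-diene CH2=CH–C(Me)=CH–CH2CH2CH2C(Me)=CH2 by Wittig olefination of methyl vinyl ketone with the ylide from 6-bromo-2-methylhex-1-ene. Enrich the E isomer (Schlosser modification or I2 isomerisation), then feed it directly into the Diels–Alder of step 2.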